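Assumption: the target SMILES carries no stereodescriptor, so the C8–C3' biaryl axis is treated as configurationally undefined and no control of axial chirality is planned; 4-(benzyloxy)-3-methoxybenzaldehyde, the benzyl ether of vanillin, is taken as a purchasable starting material.

## Structural features

The target is a biflavone of six rings: two 4H-chromen-4-one bicycles (rings A and C of each flavone) and two 2-aryl rings B. A chrysoeriol unit (5,7-dihydroxy, ring B with 3'-methoxy and 4'-hydroxy) is bonded through C8 of its ring A to C3' of ring B of an apigenin unit (5,7,4'-trihydroxyflavone). This one C(sp2)–C(sp2) bond is the only link between the halves. There is no stereocentre; the interflavone axis has three ortho substituents (C8a–O1, C7–O and C4'–O) but is not defined in the target. The fragile elements are: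
- the six free phenols, which are therefore unveiled only in the last step;
- the two pyranones, vinylogous esters that hot alkali opens and hard nucleophiles attack at C4 or C2;
- the single 3'-methyl ether, which must survive every deprotection;
- the 5-oxygenated, 8-substituted ring A, which can isomerise to the 6-substituted flavone by ring opening and reclosure in strong acid once the 5-hydroxyl is free.

The real difficulty is the hindered biaryl bond with unambiguous regiochemistry on both sides (C8 and not C6 of chrysoeriol, C3' and not C2' of apigenin), together with the differentiation of six phenolic oxygens from one methylated oxygen. The key step uses the substitution pattern of apigenin ring B: C1' (pyranone carbon), C3' (bond to C8) and C4' (oxygen) stand 1,3,4, so the oxygen is para to C1' and ortho to C3'. A 5-carboxylated 2-pyrone that adds across an aryl ynol ether and loses CO2 delivers exactly this pattern, so ring B is grown on C8 instead of being coupled to it.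

## Logic of the disconnections

19 from 18. The six O–CH2Ph bonds are cut. One kind of protecting group, orthogonal to the 3'-methyl ether, keeps all six phenols masked to the end, so every earlier intermediate is a neutral, soluble ether that is not prone to oxidation. The forward step must cleave benzyl ethers without reducing either pyranone C2=C3 bond.

18 from 16 and 2. In the apigenin unit the O1–C2 bond and the C2–C3 bond are cut, the latter between an ester carbonyl carbon and a methyl ketone carbon; 17 is the open form between them. This removes a whole benzopyranone and leaves a benzoate whose ester already sits on C1'. The forward step asks an enolate to acylate an electron-rich, non-enolisable ester in the presence of the first pyranone, and the ring closure must not cost benzyl groups.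

16 from 15. Only the C4' O–benzyl bond is exchanged for an O–Si bond. The cycloaddition partner has to be a silyl ynol ether, while the condensation that follows is safer on an alkyl ether; complexity is unchanged. Desilylation and benzylation must run in one flask so that no step is added compared with a separate late desilylation.

15 from 12 and 13. The C2'–C3' and C4'–C5' bonds of apigenin ring B are cut and a CO2 bridge is put back across C2' and C5' (14). The hindered biaryl bond is never made by coupling: C3' is already attached to C8 as an alkyne carbon, and the other four ring carbons and the C1' ester come from 13. Ring B, its 1,3,4-pattern and the ester handle for the second pyranone are created together. The forward step needs one orientation of the cycloaddition and a siloxyalkyne that tolerates heating, which is why the silyl group is triisopropylsilyl.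

12 from 9. The O–Si bond and the C(sp)–O bond are cut; 10 and 11 are the anions in between. Oxygen is put on a terminal alkyne late, because an ynol ether would not survive the construction of the flavone. The forward step must oxidise an acetylide at carbon without touching the pyranone and must silylate the ynolate at oxygen.

9 from 6 and 7. The C8–C(sp) bond is cut; 8 is the silyl-capped intermediate. A two-carbon unit is attached to a ready-made, regiodefined aryl iodide. The coupling must tolerate the two ortho substituents of C8.

6 from 5. The O1–C2 bond of chrysoeriol ring C is cut and C2=C3 is taken back to the chalcone oxidation level, which opens the heterocycle to an acyclic enone. The forward oxidative cyclisation must spare the C–I bond and the benzyl ethers. Only the hydroxyl next to iodine is free, so ring closure fixes the iodine at C8.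

5 from 3 and 4. The enone C=C bond, the future C2–C3 bond of the chrysoeriol unit, is cut, giving two simple aromatic building blocks. The forward aldol condensation must work on a hindered, chelated hydroxyketone.

3 from 2. The C–I bond is cut. Placing the halogen at the acetophenone stage, ortho to the only free hydroxyl, settles C8 versus C6 before the heterocycle exists. The forward iodination must be mono- and ortho-selective.

2 from 1. Two O–benzyl bonds are cut. 2 is used twice, as ring A of both flavone units. The forward alkylation must stop at the dibenzyl ether.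

## Other disconnections considered

Alternative 1: The cut runs through ring A of the chrysoeriol unit, at C8–C8a, C6–C7 and C4a–C8a. In the forward direction 3-ethoxycyclobut-2-en-1-one A3 would be heated with the aryl siloxyalkyne A2 in a Danheiser benzannulation: four-electron ring opening to a vinylketene, [2+2] addition to the alkyne, a second ring opening and six-electron electrocyclisation. This should give the phenol A1 with free C8a hydroxyl, silylated C7 oxygen and ethylated C5 oxygen.
- In its favour: benzannulation of siloxyalkynes is the classical use of this reaction, so precedent for the key step is at least equal to, and arguably better than, that of the chosen plan. The ynolate chemistry would be run on a simple arene without a pyranone, which is clearly better than step 6 of the chosen plan. The regiochemistry (aryl group ortho to the free hydroxyl) follows from the mechanism, equal to the chosen plan.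
- Against it: A1 contains neither pyranone, so both would have to be built afterwards. C-acylation at C4a would compete with C6 and would need Lewis acid conditions that endanger the acetal and the silyl ether. The C5 ethyl ether would have to be cleaved at the end next to the 3'-methyl ether that must stay. A3 has to be prepared.
- Comparison: on structure both plans use an aryl siloxyalkyne to grow a ring next to the biaryl axis. On mechanism the alternative is the more precedented. On step economy it is estimated to be several steps longer, with a harder late differentiation of oxygens.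

Alternative 2: The cut is the C3–C4 bond of the chrysoeriol pyranone, masked as an isoxazole. In the forward direction the biaryl aldoxime A5 would be oxidised by a hypervalent iodine reagent to its nitrile oxide, which would add to the terminal alkyne A6 to give the 3,5-disubstituted isoxazole A4. Reductive N–O cleavage, hydrolysis of the enaminone to the 1,3-diketone, removal of the methoxymethyl group and cyclodehydration would follow.
- In its favour: the dipolar cycloaddition is mild, neutral and reliably regioselective with terminal alkynes. As a single reaction it is more predictable than the pyrone cycloaddition, a point on which it is better. The nitrile oxide, flanked by two ortho substituents, should resist dimerisation.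
- Against it: A5 already contains the hindered biaryl bond and the complete apigenin unit, so the central problem is moved into the preparation of A5 and not solved. The oxidant meets a very electron-rich ring. The N–O cleavage must avoid hydrogenolysis to spare the benzyl ethers. Three to four operations after the key step reach a stage that aldol condensation and oxidative cyclisation reach in two.
- Comparison: on structure it forms only one bond of a heterocycle, against a whole benzene ring and the biaryl pattern in the chosen plan. On mechanism it is equal or better in reliability. On step economy it is worse.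

Alternative 3: The cut is the C2=C3 bond in both pyranones. In the forward direction the bis(phosphoranylidene) diester A8 would be heated so that each acyl-stabilised ylide carbon attacks the neighbouring aryl ester carbonyl in an intramolecular Wittig reaction. Both rings C would close, with loss of two phosphine oxide molecules, to the hexabenzyl ether A7, which is the same compound as 18.
- In its favour: both pyranones form in one operation under neutral conditions, which is better for benzyl ethers than an acid cyclodehydration. The endgame is identical with that of the chosen plan, an equal point.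
- Against it: A8 requires the biaryl bond to be made beforehand, so again the central problem is not addressed. It also needs two haloketone-to-ylide sequences and two different O-acylations of hindered ortho-acyl phenols, one beside the biaryl axis. Stabilised ylides react with electron-rich aryl esters only at high temperature, and acyl transfer to the ylide carbon can compete.
- Comparison: on structure it is elegant and two-directional. On mechanism it is of equal reliability for simple flavones but undemonstrated as a double closure on such a crowded substrate. On step economy it is longer, and its atom economy is poor.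

Key step: step 7

## Route

Step 1
Reactants: 1 2,4,6-trihydroxyacetophenone
Product: 2 1-[2,4-bis(benzyloxy)-6-hydroxyphenyl]ethan-1-one
Conditions: BnBr (2.1 equiv), K2CO3 (2.2 equiv), DMF, rt
Reagents that add atoms: benzyl bromide, BrCc1ccccc1
Why: Williamson etherification; the para hydroxyl and one ortho hydroxyl are alkylated, and the remaining ortho hydroxyl is held in a hydrogen bond to the acetyl carbonyl, which lowers its nucleophilicity and should stop the reaction at the dibenzyl ether with two equivalents of bromide.

Step 2
Reactants: 2 1-[2,4-bis(benzyloxy)-6-hydroxyphenyl]ethan-1-one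
Product: 3 1-[4,6-bis(benzyloxy)-2-hydroxy-3-iodophenyl]ethan-1-one
Conditions: NIS (1.05 equiv), TFA (10 mol %), MeCN, 0 °C to rt, dark
Reagents that add atoms: N-iodosuccinimide, O=C1CCC(=O)N1I
Why: Electrophilic aromatic iodination; the free phenol directs to its ortho position C3, which is also para to the 6-benzyloxy group and is the usual site of halogenation of 2-hydroxy-4,6-dialkoxyacetophenones, and one equivalent of reagent avoids the diiodide. Since only this hydroxyl can later close the pyranone, the iodine is carried to C8 of the flavone.

Step 3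
Reactants: 3 1-[4,6-bis(benzyloxy)-2-hydroxy-3-iodophenyl]ethan-1-one; 4 4-(benzyloxy)-3-methoxybenzaldehyde
Product: 5 (E)-1-[4,6-bis(benzyloxy)-2-hydroxy-3-iodophenyl]-3-[4-(benzyloxy)-3-methoxyphenyl]prop-2-en-1-one
Conditions: KOH (50% aq.), EtOH–THF, rt
Reagents that add atoms: none
Why: Claisen–Schmidt condensation of the methyl ketone enolate with the non-enolisable aldehyde 4; E1cB dehydration should give the conjugated E-alkene as the thermodynamic product.

Step 4
Reactants: 5 (E)-1-[4,6-bis(benzyloxy)-2-hydroxy-3-iodophenyl]-3-[4-(benzyloxy)-3-methoxyphenyl]prop-2-en-1-one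
Product: 6 5,7-bis(benzyloxy)-2-[4-(benzyloxy)-3-methoxyphenyl]-8-iodo-4H-chromen-4-one
Conditions: I2 (10 mol %), DMSO, 120 °C
Reagents that add atoms: none
Why: Iodine-catalysed oxidative cyclisation of a 2'-hydroxychalcone: conjugate addition of the phenol (6-endo-trig) and iodine-mediated dehydrogenation should give the chromen-4-one, with DMSO reoxidising HI to I2. Catalytic iodine and short heating limit the acid exposure of the 5-benzyl ether and the C8–I bond.

Step 5
Reactants: 6 5,7-bis(benzyloxy)-2-[4-(benzyloxy)-3-methoxyphenyl]-8-iodo-4H-chromen-4-one; 7 ethynyltrimethylsilane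
Product: 9 5,7-bis(benzyloxy)-2-[4-(benzyloxy)-3-methoxyphenyl]-8-ethynyl-4H-chromen-4-one, via 8-[(trimethylsilyl)ethynyl] flavone 8 (not isolated)
Conditions: (i) PdCl2(PPh3)2 (5 mol %), CuI (10 mol %), Et3N, DMF, 65 °C, sealed vessel; (ii) MeOH, K2CO3, rt
Reagents that add atoms: none
Why: Sonogashira coupling: zerovalent palladium, formed in situ from the divalent precatalyst, inserts into the C8–I bond, the copper acetylide transmetalates and reductive elimination forms the C8–C(sp) bond. The silyl cap prevents double arylation and is then removed by methanolysis in the same flask.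

Step 6
Reactants: 9 5,7-bis(benzyloxy)-2-[4-(benzyloxy)-3-methoxyphenyl]-8-ethynyl-4H-chromen-4-one
Product: 12 5,7-bis(benzyloxy)-2-[4-(benzyloxy)-3-methoxyphenyl]-8-{[tri(propan-2-yl)silyloxy]ethynyl}-4H-chromen-4-one, via lithium acetylide 10 (not isolated), via lithium ynolate 11 (not isolated)
Conditions: (i) LiHMDS (1.1 equiv), THF, −78 °C; (ii) t-BuOOLi [from t-BuOOH (1.1 equiv) and LiHMDS (1.1 equiv), THF, −78 °C], −78 to 0 °C; (iii) TIPSOTf (1.3 equiv), −78 to 0 °C
Reagents that add atoms: tert-butyl hydroperoxide, CC(C)(C)OO; triisopropylsilyl trifluoromethanesulfonate, CC(C)[Si](OS(=O)(=O)C(F)(F)F)(C(C)C)C(C)C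
Why: Acetylide oxidation followed by O-silylation: the carbon of 10 attacks the electrophilic oxygen of lithium tert-butyl peroxide with loss of tert-butoxide to give ynolate 11, and the bulky silyl triflate traps 11 on oxygen, the known way to triisopropylsiloxyalkynes from terminal alkynes. LiHMDS is non-nucleophilic and the pyranone is a deactivated, peri-shielded vinylogous ester, which should keep the flavone intact between −78 and 0 °C.

Step 7
Reactants: 12 5,7-bis(benzyloxy)-2-[4-(benzyloxy)-3-methoxyphenyl]-8-{[tri(propan-2-yl)silyloxy]ethynyl}-4H-chromen-4-one; 13 methyl coumalate (methyl 2-oxo-2H-pyran-5-carboxylate)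
Product: 15 methyl 3-{5,7-bis(benzyloxy)-2-[4-(benzyloxy)-3-methoxyphenyl]-4-oxo-4H-chromen-8-yl}-4-[tri(propan-2-yl)silyloxy]benzoate, via bridged bicyclic lactone 14 (not isolated)
Conditions: 13 (3 equiv), PhMe, 110 °C, sealed tube, Ar
Reagents that add atoms: none
Why: Inverse-electron-demand Diels–Alder reaction: the electron-poor diene C3=C4–C5=C6 of 13 adds to the electron-rich triple bond of 12 in an asynchronous [4+2], in which the bond from the aryl-bearing alkyne carbon to C6 of the pyrone (the future C2'–C3' bond) runs ahead of the bond from the oxygen-bearing carbon to C3 (the future C4'–C5' bond). The bridged lactone 14 then loses CO2 by a retro-[4+2] driven by aromatisation, so the new benzene ring appears directly at the arene oxidation level. The closest known reaction type is the cycloaddition–decarboxylation of methyl coumalate with alkoxyalkynes, ynamines and ketene acetals, which gives benzoates with the heteroatom para to the ester; the aryl siloxyalkyne is a more hindered member of the same class of electron-rich two-carbon partners. Ring B is closed by an intermolecular [4+2] that forms two C–C bonds inside a 2-oxabicyclo[2.2.2]octadiene, and the two-atom lactone bridge is then extruded. The two bridgehead stereocentres of 14 form as a racemate and are erased when CO2 leaves, so no stereocentre has to be controlled. The step needs a single orientation: the most nucleophilic alkyne carbon (β to the silyloxy group, the one bearing the flavone) pairs with C6 of 13, the terminus conjugated to both the ester and the lactone carbonyl, which places the silyloxy group para to the ester and the chrysoeriol C8 ortho to that oxygen. Purely thermal conditions without acid or silver salts are chosen so that the siloxyalkyne is not turned into a ketenium ion that the neighbouring 7-benzyloxy oxygen could trap, and the triisopropylsilyl group slows the 1,3-silyl shift to a silylketene at this temperature.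

Step 8
Reactants: 15 methyl 3-{5,7-bis(benzyloxy)-2-[4-(benzyloxy)-3-methoxyphenyl]-4-oxo-4H-chromen-8-yl}-4-[tri(propan-2-yl)silyloxy]benzoate
Product: 16 methyl 4-(benzyloxy)-3-{5,7-bis(benzyloxy)-2-[4-(benzyloxy)-3-methoxyphenyl]-4-oxo-4H-chromen-8-yl}benzoate
Conditions: CsF (3 equiv), BnBr (1.5 equiv), DMF, 50 °C
Reagents that add atoms: benzyl bromide, BrCc1ccccc1
Why: Fluoride cleaves the aryl O–Si bond and the caesium phenoxide is benzylated in the same flask (Williamson etherification). The exchange replaces a base-labile aryl silyl ether by an ether that tolerates the enolate chemistry of step 9 and leaves with the other benzyl groups in step 10.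

Step 9
Reactants: 16 methyl 4-(benzyloxy)-3-{5,7-bis(benzyloxy)-2-[4-(benzyloxy)-3-methoxyphenyl]-4-oxo-4H-chromen-8-yl}benzoate; 2 1-[2,4-bis(benzyloxy)-6-hydroxyphenyl]ethan-1-one
Product: 18 5,7-bis(benzyloxy)-8-{2-(benzyloxy)-5-[5,7-bis(benzyloxy)-4-oxo-4H-chromen-2-yl]phenyl}-2-[4-(benzyloxy)-3-methoxyphenyl]-4H-chromen-4-one, via 1,3-diketone 17 (not isolated)
Conditions: (i) 2 (1.5 equiv), LiHMDS (4.5 equiv), THF, −78 to 0 °C, then 16, 0 °C to rt; AcOH quench; (ii) TsOH·H2O (0.3 equiv), PhMe, 90 °C
Reagents that add atoms: none
Why: Crossed Claisen condensation of the phenoxide–enolate dianion of 2 with the non-enolisable ester 16, driven by deprotonation of the 1,3-diketone 17. Mild acid then promotes attack of the phenol on the aryl ketone carbonyl and loss of water (cyclodehydration) to close the apigenin pyranone.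

Step 10
Reactants: 18 5,7-bis(benzyloxy)-8-{2-(benzyloxy)-5-[5,7-bis(benzyloxy)-4-oxo-4H-chromen-2-yl]phenyl}-2-[4-(benzyloxy)-3-methoxyphenyl]-4H-chromen-4-one
Product: 19 8-[5-(5,7-dihydroxy-4-oxo-4H-chromen-2-yl)-2-hydroxyphenyl]-5,7-dihydroxy-2-(4-hydroxy-3-methoxyphenyl)-4H-chromen-4-one (target)
Conditions: H2 (1 atm), 10% Pd/C, THF–MeOH, rt
Reagents that add atoms: none
Why: Heterogeneous hydrogenolysis of the six benzyl aryl ethers; the aryl methyl ether is inert, and the conjugated C2=C3 bonds of the pyranones are reduced far more slowly than benzylic C–O bonds are cleaved at one atmosphere.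

## Compound list

1 | 2,4,6-trihydroxyacetophenone | CC(=O)c1c(O)cc(O)cc1O | starting material
2 | 1-[2,4-bis(benzyloxy)-6-hydroxyphenyl]ethan-1-one | CC(=O)c1c(O)cc(OCc2ccccc2)cc1OCc1ccccc1 | intermediate
3 | 1-[4,6-bis(benzyloxy)-2-hydroxy-3-iodophenyl]ethan-1-one | CC(=O)c1c(O)c(I)c(OCc2ccccc2)cc1OCc1ccccc1 | intermediate
4 | 4-(benzyloxy)-3-methoxybenzaldehyde | COc1cc(C=O)ccc1OCc1ccccc1 | starting material
5 | (E)-1-[4,6-bis(benzyloxy)-2-hydroxy-3-iodophenyl]-3-[4-(benzyloxy)-3-methoxyphenyl]prop-2-en-1-one | COc1cc(/C=C/C(=O)c2c(O)c(I)c(OCc3ccccc3)cc2OCc2ccccc2)ccc1OCc1ccccc1 | intermediate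
6 | 5,7-bis(benzyloxy)-2-[4-(benzyloxy)-3-methoxyphenyl]-8-iodo-4H-chromen-4-one | COc1cc(-c2cc(=O)c3c(OCc4ccccc4)cc(OCc4ccccc4)c(I)c3o2)ccc1OCc1ccccc1 | intermediate
7 | ethynyltrimethylsilane | C#C[Si](C)(C)C | starting material
8 | 5,7-bis(benzyloxy)-2-[4-(benzyloxy)-3-methoxyphenyl]-8-[(trimethylsilyl)ethynyl]-4H-chromen-4-one | COc1cc(-c2cc(=O)c3c(OCc4ccccc4)cc(OCc4ccccc4)c(C#C[Si](C)(C)C)c3o2)ccc1OCc1ccccc1 | intermediate
9 | 5,7-bis(benzyloxy)-2-[4-(benzyloxy)-3-methoxyphenyl]-8-ethynyl-4H-chromen-4-one | COc1cc(-c2cc(=O)c3c(OCc4ccccc4)cc(OCc4ccccc4)c(C#C)c3o2)ccc1OCc1ccccc1 | intermediate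
10 | lithium acetylide of 9, ({5,7-bis(benzyloxy)-2-[4-(benzyloxy)-3-methoxyphenyl]-4-oxo-4H-chromen-8-yl}ethynyl)lithium | COc1cc(-c2cc(=O)c3c(OCc4ccccc4)cc(OCc4ccccc4)c(C#C[Li])c3o2)ccc1OCc1ccccc1 | intermediate
11 | lithium 2-{5,7-bis(benzyloxy)-2-[4-(benzyloxy)-3-methoxyphenyl]-4-oxo-4H-chromen-8-yl}ethyn-1-olate | COc1cc(-c2cc(=O)c3c(OCc4ccccc4)cc(OCc4ccccc4)c(C#CO[Li])c3o2)ccc1OCc1ccccc1 | intermediate
12 | 5,7-bis(benzyloxy)-2-[4-(benzyloxy)-3-methoxyphenyl]-8-{[tri(propan-2-yl)silyloxy]ethynyl}-4H-chromen-4-one | COc1cc(-c2cc(=O)c3c(OCc4ccccc4)cc(OCc4ccccc4)c(C#CO[Si](C(C)C)(C(C)C)C(C)C)c3o2)ccc1OCc1ccccc1 | intermediate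
13 | methyl coumalate (methyl 2-oxo-2H-pyran-5-carboxylate) | COC(=O)c1ccc(=O)oc1 | starting material
14 | methyl 6-{5,7-bis(benzyloxy)-2-[4-(benzyloxy)-3-methoxyphenyl]-4-oxo-4H-chromen-8-yl}-3-oxo-5-[tri(propan-2-yl)silyloxy]-2-oxabicyclo[2.2.2]octa-5,7-diene-7-carboxylate (racemic; relative configuration fixed by the bridge) | COc1cc(-c2cc(=O)c3c(OCc4ccccc4)cc(OCc4ccccc4)c(C4=C(O[Si](C(C)C)(C(C)C)C(C)C)C5C=C(C(=O)OC)C4OC5=O)c3o2)ccc1OCc1ccccc1 | intermediate
15 | methyl 3-{5,7-bis(benzyloxy)-2-[4-(benzyloxy)-3-methoxyphenyl]-4-oxo-4H-chromen-8-yl}-4-[tri(propan-2-yl)silyloxy]benzoate | COc1cc(-c2cc(=O)c3c(OCc4ccccc4)cc(OCc4ccccc4)c(-c4cc(C(=O)OC)ccc4O[Si](C(C)C)(C(C)C)C(C)C)c3o2)ccc1OCc1ccccc1 | intermediate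
16 | methyl 4-(benzyloxy)-3-{5,7-bis(benzyloxy)-2-[4-(benzyloxy)-3-methoxyphenyl]-4-oxo-4H-chromen-8-yl}benzoate | COc1cc(-c2cc(=O)c3c(OCc4ccccc4)cc(OCc4ccccc4)c(-c4cc(C(=O)OC)ccc4OCc4ccccc4)c3o2)ccc1OCc1ccccc1 | intermediate
17 | 1-[2,4-bis(benzyloxy)-6-hydroxyphenyl]-3-(4-(benzyloxy)-3-{5,7-bis(benzyloxy)-2-[4-(benzyloxy)-3-methoxyphenyl]-4-oxo-4H-chromen-8-yl}phenyl)propane-1,3-dione | COc1cc(-c2cc(=O)c3c(OCc4ccccc4)cc(OCc4ccccc4)c(-c4cc(C(=O)CC(=O)c5c(O)cc(OCc6ccccc6)cc5OCc5ccccc5)ccc4OCc4ccccc4)c3o2)ccc1OCc1ccccc1 | intermediate
18 | 5,7-bis(benzyloxy)-8-{2-(benzyloxy)-5-[5,7-bis(benzyloxy)-4-oxo-4H-chromen-2-yl]phenyl}-2-[4-(benzyloxy)-3-methoxyphenyl]-4H-chromen-4-one | COc1cc(-c2cc(=O)c3c(OCc4ccccc4)cc(OCc4ccccc4)c(-c4cc(-c5cc(=O)c6c(OCc7ccccc7)cc(OCc7ccccc7)cc6o5)ccc4OCc4ccccc4)c3o2)ccc1OCc1ccccc1 | intermediate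
19 | 8-[5-(5,7-dihydroxy-4-oxo-4H-chromen-2-yl)-2-hydroxyphenyl]-5,7-dihydroxy-2-(4-hydroxy-3-methoxyphenyl)-4H-chromen-4-one | COc1cc(-c2cc(=O)c3c(O)cc(O)c(-c4cc(-c5cc(=O)c6c(O)cc(O)cc6o5)ccc4O)c3o2)ccc1O | target

## Step count and least certain steps

Total: 10 steps. Longest linear sequence: 10 steps (1 to 19 through steps 1 to 10); 2 from step 1 is used a second time in step 9.

Step 7 (key step). The flavone with its two ortho substituents may slow the cycloaddition. Thermal 1,3-silyl migration to a silylketene, dimerisation of the siloxyalkyne or adventitious desilylation could then consume 12 before ring B forms. A reversed orientation of addition is less likely but would put the oxygen meta to the ester. The fallback gives up ring construction for cross-coupling; it sets out from 6 and returns at 16. Commercial methyl 3-bromo-4-hydroxybenzoate would be benzylated (BnBr, K2CO3, DMF) to methyl 4-(benzyloxy)-3-bromobenzoate F1. Miyaura borylation (B2pin2, PdCl2(dppf), KOAc, dioxane, 90 °C) would give methyl 4-(benzyloxy)-3-(4,4,5,5-tetramethyl-1,3,2-dioxaborolan-2-yl)benzoate F2. Suzuki–Miyaura coupling of F2 with 6 (Pd(OAc)2, SPhos, K3PO4, toluene–water, 90 °C) should give 16, and steps 5 to 8 would no longer be needed.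

Step 6. The acetylide, the peroxide anion or the ynolate may add to C4 or C2 of the pyranone. Silylation may occur on carbon instead of oxygen, and the siloxyalkyne may hydrolyse during purification. The fallback keeps the pyrone cycloaddition but replaces the ynol ether by a ketene acetal of the same oxidation level, so no acetylide oxidation is required; it sets out from 6 and returns at 15. Palladium-catalysed coupling of 6 with the Reformatsky reagent of benzyl bromoacetate (BrZnCH2CO2Bn, Pd2(dba)3, P(t-Bu)3, THF, rt to 50 °C) would give benzyl 2-{5,7-bis(benzyloxy)-2-[4-(benzyloxy)-3-methoxyphenyl]-4-oxo-4H-chromen-8-yl}acetate F3. Enolisation with in situ trapping (LiHMDS, TIPSOTf, THF, −78 °C) would give its benzyl triisopropylsilyl ketene acetal F4. Heating F4 with 13 in toluene should give 15 after cycloaddition and loss of CO2 and benzyl alcohol. Should silanol leave instead, 16 would form directly.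

Step 9. Intermolecular acylation of the dianion by an electron-rich, hindered ester may be sluggish, so that the enolate decomposes or the ester is recovered. The acid ring closure may also cost the labile 5-benzyl ethers. The fallback makes the C–C bond intramolecularly; it sets out from 16 and returns at 17. Saponification (LiOH, THF–water, 40 °C) would give 4-(benzyloxy)-3-{5,7-bis(benzyloxy)-2-[4-(benzyloxy)-3-methoxyphenyl]-4-oxo-4H-chromen-8-yl}benzoic acid F5. Esterification of the phenol of 2 with F5 (EDC·HCl, DMAP, CH2Cl2) would give 2-acetyl-3,5-bis(benzyloxy)phenyl 4-(benzyloxy)-3-{5,7-bis(benzyloxy)-2-[4-(benzyloxy)-3-methoxyphenyl]-4-oxo-4H-chromen-8-yl}benzoate F6. Baker–Venkataraman rearrangement of F6 (KOH, pyridine, 50 °C) should give 17, which is cyclised as in step 9.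

Step 10. Debenzylation may stall because partly deprotected biflavones are poorly soluble and adsorb on the catalyst. Prolonged hydrogenation may then begin to saturate a pyranone C2=C3 bond. The fallback replaces hydrogenolysis by Lewis acid cleavage with a cation scavenger; it sets out from 18 and returns at 19. BCl3 with pentamethylbenzene in CH2Cl2 at −78 °C should cleave the six benzyl ethers by benzyl cation transfer to the scavenger while the aryl methyl ether is spared at that temperature. This fallback makes no new compound (F0).

## Further compounds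

F1 | step 7 | methyl 4-(benzyloxy)-3-bromobenzoate | COC(=O)c1ccc(OCc2ccccc2)c(Br)c1
F2 | step 7 | methyl 4-(benzyloxy)-3-(4,4,5,5-tetramethyl-1,3,2-dioxaborolan-2-yl)benzoate | COC(=O)c1ccc(OCc2ccccc2)c(B2OC(C)(C)C(C)(C)O2)c1
F3 | step 6 | benzyl 2-{5,7-bis(benzyloxy)-2-[4-(benzyloxy)-3-methoxyphenyl]-4-oxo-4H-chromen-8-yl}acetate | COc1cc(-c2cc(=O)c3c(OCc4ccccc4)cc(OCc4ccccc4)c(CC(=O)OCc4ccccc4)c3o2)ccc1OCc1ccccc1
F4 | step 6 | 5,7-bis(benzyloxy)-8-{2-(benzyloxy)-2-[tri(propan-2-yl)silyloxy]ethenyl}-2-[4-(benzyloxy)-3-methoxyphenyl]-4H-chromen-4-one (alkene geometry not controlled and immaterial) | COc1cc(-c2cc(=O)c3c(OCc4ccccc4)cc(OCc4ccccc4)c(C=C(OCc4ccccc4)O[Si](C(C)C)(C(C)C)C(C)C)c3o2)ccc1OCc1ccccc1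
F5 | step 9 | 4-(benzyloxy)-3-{5,7-bis(benzyloxy)-2-[4-(benzyloxy)-3-methoxyphenyl]-4-oxo-4H-chromen-8-yl}benzoic acid | COc1cc(-c2cc(=O)c3c(OCc4ccccc4)cc(OCc4ccccc4)c(-c4cc(C(=O)O)ccc4OCc4ccccc4)c3o2)ccc1OCc1ccccc1
F6 | step 9 | 2-acetyl-3,5-bis(benzyloxy)phenyl 4-(benzyloxy)-3-{5,7-bis(benzyloxy)-2-[4-(benzyloxy)-3-methoxyphenyl]-4-oxo-4H-chromen-8-yl}benzoate | COc1cc(-c2cc(=O)c3c(OCc4ccccc4)cc(OCc4ccccc4)c(-c4cc(C(=O)Oc5cc(OCc6ccccc6)cc(OCc6ccccc6)c5C(C)=O)ccc4OCc4ccccc4)c3o2)ccc1OCc1ccccc1
F0 | step 10 | none | none
A1 | alternative 1 | 2-[2-(benzyloxy)-5-(1,3-dioxolan-2-yl)phenyl]-5-ethoxy-3-[tri(propan-2-yl)silyloxy]phenol | CCOc1cc(O)c(-c2cc(C3OCCO3)ccc2OCc2ccccc2)c(O[Si](C(C)C)(C(C)C)C(C)C)c1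
A2 | alternative 1 | 2-(4-(benzyloxy)-3-{[tri(propan-2-yl)silyloxy]ethynyl}phenyl)-1,3-dioxolane | CC(C)[Si](OC#Cc1cc(C2OCCO2)ccc1OCc1ccccc1)(C(C)C)C(C)C
A3 | alternative 1 | 3-ethoxycyclobut-2-en-1-one | CCOC1=CC(=O)C1
A4 | alternative 2 | 3-[4,6-bis(benzyloxy)-3-{2-(benzyloxy)-5-[5,7-bis(benzyloxy)-4-oxo-4H-chromen-2-yl]phenyl}-2-(methoxymethoxy)phenyl]-5-[4-(benzyloxy)-3-methoxyphenyl]-1,2-oxazole | COCOc1c(-c2cc(-c3ccc(OCc4ccccc4)c(OC)c3)on2)c(OCc2ccccc2)cc(OCc2ccccc2)c1-c1cc(-c2cc(=O)c3c(OCc4ccccc4)cc(OCc4ccccc4)cc3o2)ccc1OCc1ccccc1
A5 | alternative 2 | (E)-4,6-bis(benzyloxy)-3-{2-(benzyloxy)-5-[5,7-bis(benzyloxy)-4-oxo-4H-chromen-2-yl]phenyl}-2-(methoxymethoxy)benzaldehyde oxime | COCOc1c(/C=N/O)c(OCc2ccccc2)cc(OCc2ccccc2)c1-c1cc(-c2cc(=O)c3c(OCc4ccccc4)cc(OCc4ccccc4)cc3o2)ccc1OCc1ccccc1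
A6 | alternative 2 | 1-(benzyloxy)-4-ethynyl-2-methoxybenzene | COc1cc(C#C)ccc1OCc1ccccc1
A7 | alternative 3 | hexa-O-benzyl ether of the target, identical with 18 | COc1cc(-c2cc(=O)c3c(OCc4ccccc4)cc(OCc4ccccc4)c(-c4cc(-c5cc(=O)c6c(OCc7ccccc7)cc(OCc7ccccc7)cc6o5)ccc4OCc4ccccc4)c3o2)ccc1OCc1ccccc1
A8 | alternative 3 | 3,5-bis(benzyloxy)-2-[(triphenylphosphoranylidene)acetyl]phenyl 4-(benzyloxy)-3-(4,6-bis(benzyloxy)-2-{[4-(benzyloxy)-3-methoxybenzoyl]oxy}-3-[(triphenylphosphoranylidene)acetyl]phenyl)benzoate | O=C(C=P(c1ccccc1)(c1ccccc1)c1ccccc1)c1c(OCc2ccccc2)cc(OCc2ccccc2)c(-c2cc(C(=O)Oc3cc(OCc4ccccc4)cc(OCc4ccccc4)c3C(=O)C=P(c3ccccc3)(c3ccccc3)c3ccccc3)ccc2OCc2ccccc2)c1OC(=O)c1ccc(OCc2ccccc2)c(OC)c1
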